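**Retrosynthetic overview**
- The target is made in the last step from the open-chain, fully deprotected 3-amino-5-hydroxyphenyl seco acid: phenol → aminobenzoquinone, the β-diketone carbon C12 adds to the quinone, the ketol dehydrates and aromatises, and the hydroquinone is reoxidised.
- Seco acid ⇒ C9=C10 cross-metathesis of a C1–C9 polypropionate alkene with an aryl ketol/isopropenyl diketone head group, then nitro reduction and desilylation.
- Head group ⇒ dianion aldol of 2-methylhept-1-ene-3,5-dione with 3-hydroxy-5-nitrobenzaldehyde.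
- Polypropionate ⇒ Z-crotylboration (C7, C8) ⇐ 9-BBN hydroboration (C6) ⇐ β-ketoimide anti aldol with methacrolein and syn reduction (C3–C5) ⇐ Evans syn aldol/oxidation (C2).
- Ring order: ring A (aminoquinone ring) is the purchased benzene ring; ring B (hydroxy-methyl benzenoid ring) is the only ring made and is closed in the final step.

Chain numbering: C1 = carboxyl carbon, C11 = ketone on the arene; C12–C15 are the carbons that end up in ring B.

Assumption: the ketol centres C14 and C15 (compounds 22–26) are carried as mixtures because both are erased on aromatisation, and compounds 14, 16, 17 and 20 are taken as catalogue chemicals.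

**Step 1**
Reactants: 1 (4R)-4-benzyl-3-propanoyl-1,3-oxazolidin-2-one; 2 propanal
Product: 4 (4R)-4-benzyl-3-[(2R,3S)-3-hydroxy-2-methylpentanoyl]-1,3-oxazolidin-2-one, via dibutylboron Z-enolate 3 (not isolated)
Conditions: Bu2BOTf, Et3N, CH2Cl2, −78 to 0 °C; then 2, −78 to 0 °C; pH 7 buffer, MeOH, 30% H2O2
Reagents that add atoms: none
Why: Evans syn aldol through a Zimmerman–Traxler chair in which the (R)-benzyl auxiliary shields one enolate face, setting C2 as R (the C3 carbinol is oxidised in step 2).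

**Step 2**
Reactants: 4 (4R)-4-benzyl-3-[(2R,3S)-3-hydroxy-2-methylpentanoyl]-1,3-oxazolidin-2-one
Product: 5 (4R)-4-benzyl-3-[(2R)-2-methyl-3-oxopentanoyl]-1,3-oxazolidin-2-one
Conditions: Dess–Martin periodinane, pyridine, CH2Cl2, 0 °C to rt
Reagents that add atoms: none
Why: Dess–Martin oxidation gives the β-ketoimide, whose C2 centre does not epimerise because allylic strain keeps the C2–H bond out of alignment with both carbonyl groups.

**Step 3**
Reactants: 5 (4R)-4-benzyl-3-[(2R)-2-methyl-3-oxopentanoyl]-1,3-oxazolidin-2-one; 6 methacrolein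
Product: 8 (4R)-4-benzyl-3-[(2R,4S,5R)-5-hydroxy-2,4,6-trimethyl-3-oxohept-6-enoyl]-1,3-oxazolidin-2-one, via dicyclohexylboron E-enolate 7 (not isolated)
Conditions: (c-C6H11)2BCl, Me2NEt, Et2O, 0 °C; then 6, −78 °C; MeOH, pH 7 buffer, 30% H2O2
Reagents that add atoms: none
Why: Evans β-ketoimide anti aldol, in which the E-boron enolate reacts through a chair transition state and the C2 methyl centre directs the aldehyde to give the 2,4-anti-4,5-anti adduct, setting C4 and C5.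

**Step 4**
Reactants: 8 (4R)-4-benzyl-3-[(2R,4S,5R)-5-hydroxy-2,4,6-trimethyl-3-oxohept-6-enoyl]-1,3-oxazolidin-2-one
Product: 9 (4R)-4-benzyl-3-[(2R,3S,4R,5R)-3,5-dihydroxy-2,4,6-trimethylhept-6-enoyl]-1,3-oxazolidin-2-one
Conditions: Zn(BH4)2, CH2Cl2/Et2O, −78 to −30 °C; aq. NH4Cl
Reagents that add atoms: none
Why: Chelation-controlled 1,3-syn reduction of the β-hydroxy ketone (zinc chelate, external hydride) sets C3 syn to the C5 hydroxyl, and the C2 methyl group favours the same face.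

**Step 5**
Reactants: 9 (4R)-4-benzyl-3-[(2R,3S,4R,5R)-3,5-dihydroxy-2,4,6-trimethylhept-6-enoyl]-1,3-oxazolidin-2-one
Product: 10 (4R)-4-benzyl-3-[(2R,3S,4R,5R)-2,4,6-trimethyl-3,5-bis(triethylsilyloxy)hept-6-enoyl]-1,3-oxazolidin-2-one
Conditions: TESOTf, 2,6-lutidine, CH2Cl2, −78 °C
Reagents that add atoms: triethylsilyl trifluoromethanesulfonate, CC[Si](CC)(CC)OS(=O)(=O)C(F)(F)F
Why: Fast low-temperature silylation of both hydroxyls blocks lactonisation of the C5 hydroxyl onto the imide and protects the diol for the steps up to the metathesis.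

**Step 6**
Reactants: 10 (4R)-4-benzyl-3-[(2R,3S,4R,5R)-2,4,6-trimethyl-3,5-bis(triethylsilyloxy)hept-6-enoyl]-1,3-oxazolidin-2-one
Product: 12 (2R,3S,4S,5S,6S)-7-hydroxy-2,4,6-trimethyl-3,5-bis(triethylsilyloxy)heptanoic acid, via B-alkyl-9-BBN adduct 11 (not isolated)
Conditions: 9-BBN dimer, THF, 0 °C to rt; then LiOH, 30% H2O2, THF/H2O, 0 °C; Na2SO3; HCl to pH 3
Reagents that add atoms: hydrogen peroxide, OO
Why: Still–Barrish hydroboration of the 1,1-disubstituted alkene occurs anti to the allylic silyloxy centre and sets C6, and the basic peroxide work-up both oxidises the C–B bond and removes the auxiliary (Evans LiOOH cleavage) without touching C2.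

**Step 7**
Reactants: 12 (2R,3S,4S,5S,6S)-7-hydroxy-2,4,6-trimethyl-3,5-bis(triethylsilyloxy)heptanoic acid
Product: 13 (2R,3S,4S,5R,6R)-2,4,6-trimethyl-7-oxo-3,5-bis(triethylsilyloxy)heptanoic acid
Conditions: Dess–Martin periodinane, pyridine, CH2Cl2, 0 °C to rt; used crude
Reagents that add atoms: none
Why: Buffered Dess–Martin oxidation gives the α-methyl aldehyde without epimerising C6 and tolerates the free acid and the silyl ethers.

**Step 8**
Reactants: 13 (2R,3S,4S,5R,6R)-2,4,6-trimethyl-7-oxo-3,5-bis(triethylsilyloxy)heptanoic acid; 14 2-[(2Z)-but-2-en-1-yl]-4,4,5,5-tetramethyl-1,3,2-dioxaborolane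
Product: 15 (2R,3S,4S,5S,6S,7S,8R)-7-hydroxy-2,4,6,8-tetramethyl-3,5-bis(triethylsilyloxy)dec-9-enoic acid
Conditions: 14 (2 equiv), toluene (1 M), 4 Å sieves, −20 °C to rt, 36 h; aq. NaHCO3
Reagents that add atoms: none
Why: Z-crotylboration through a closed chair transition state gives the 7,8-syn relationship, and the intrinsic anti-Felkin preference of Z-crotylboronates with α-methyl aldehydes gives the 6,7-anti relationship (about 9:1 expected, minor isomer removed by chromatography).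

**Step 9**
Reactants: 16 3-methylbut-3-en-2-one; 17 N-methoxy-N-methylpropanamide
Product: 19 2-methylhept-1-ene-3,5-dione, via lithium dienolate 18 (not isolated)
Conditions: LiN(iPr)2, THF, −78 °C; then 17, −78 to 0 °C; 1 M HCl
Reagents that add atoms: none
Why: Claisen-type C-acylation of the only possible kinetic enolate by a Weinreb amide, whose chelated tetrahedral adduct survives until the acid quench and so prevents over-reaction.

**Step 10**
Reactants: 19 2-methylhept-1-ene-3,5-dione; 20 3-hydroxy-5-nitrobenzaldehyde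
Product: 22 1-hydroxy-1-(3-hydroxy-5-nitrophenyl)-2,6-dimethylhept-6-ene-3,5-dione, via dilithium dianion 21 (not isolated)
Conditions: 19 (2.2 equiv), LiN(iPr)2 (4.5 equiv), THF, −78 to 0 to −78 °C; then 20 (1 equiv), −78 °C; AcOH quench
Reagents that add atoms: none
Why: Hauser-type 1,3-diketone dianion aldol at the terminal carbanion; one equivalent of dianion deprotonates the phenol, whose meta phenoxide leaves the aldehyde electrophilic, and the ketol stereochemistry is irrelevant.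

**Step 11**
Reactants: 15 (2R,3S,4S,5S,6S,7S,8R)-7-hydroxy-2,4,6,8-tetramethyl-3,5-bis(triethylsilyloxy)dec-9-enoic acid; 22 1-hydroxy-1-(3-hydroxy-5-nitrophenyl)-2,6-dimethylhept-6-ene-3,5-dione
Product: 23 (2R,3S,4S,5S,6S,7S,8R,9E)-7,15-dihydroxy-15-(3-hydroxy-5-nitrophenyl)-2,4,6,8,10,14-hexamethyl-11,13-dioxo-3,5-bis(triethylsilyloxy)pentadec-9-enoic acid
Conditions: 22 (3 equiv), second-generation Hoveyda–Grubbs catalyst RuCl2(H2IMes)(=CH-C6H4-2-O-iPr) (2 × 5 mol%), CH2Cl2, 40 °C, argon sparge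
Reagents that add atoms: none
Why: Olefin cross-metathesis of a terminal alkene with a 1,1-disubstituted enone that does not homodimerise gives the trisubstituted E-enone under thermodynamic control, driven by loss of ethylene; no stereocentre is touched.

**Step 12**
Reactants: 23 (2R,3S,4S,5S,6S,7S,8R,9E)-7,15-dihydroxy-15-(3-hydroxy-5-nitrophenyl)-2,4,6,8,10,14-hexamethyl-11,13-dioxo-3,5-bis(triethylsilyloxy)pentadec-9-enoic acid
Product: 24 (2R,3S,4S,5S,6S,7S,8R,9E)-15-(3-amino-5-hydroxyphenyl)-3,5,7,15-tetrahydroxy-2,4,6,8,10,14-hexamethyl-11,13-dioxopentadec-9-enoic acid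
Conditions: Zn dust, AcOH/THF/H2O 3:1:1, 0 °C, 30 min; filter; filtrate at rt, 12 h; lyophilise
Reagents that add atoms: none
Why: Dissolving-metal reduction of the nitroarene to the aniline is fast at 0 °C, and the same aqueous acetic acid then hydrolyses both triethylsilyl ethers once the zinc has been filtered off, so the enone is not exposed to metal for long.

**Step 13**
Reactants: 24 (2R,3S,4S,5S,6S,7S,8R,9E)-15-(3-amino-5-hydroxyphenyl)-3,5,7,15-tetrahydroxy-2,4,6,8,10,14-hexamethyl-11,13-dioxopentadec-9-enoic acid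
Product: 28 (2R,3S,4S,5S,6S,7S,8R,9E)-11-(6-amino-2-hydroxy-3-methyl-5,8-dioxo-5,8-dihydronaphthalen-1-yl)-3,5,7-trihydroxy-2,4,6,8,10-pentamethyl-11-oxoundec-9-enoic acid, via aminobenzoquinone seco acid 25 (not isolated), via cyclised ketol hydroquinone 26 (not isolated), via aminonaphthalenetriol 27 (not isolated)
Conditions: Fremy's salt K2[ON(SO3)2] (4.5 equiv), KH2PO4/K2HPO4 buffer pH 7.5, acetone/H2O, 0 °C to rt, high dilution; acidify to pH 4; reversed-phase HPLC
Reagents that add atoms: Fremy's salt (dipotassium nitrosodisulfonate), [K+].[K+].[O]N(S(=O)(=O)[O-])S(=O)(=O)[O-]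
Why: Proposed new method: Teuber oxidation of the phenol at its free para position (between the side chain and the amino group) gives the 2-amino-6-alkylbenzoquinone, whose ring carbon next to the side chain is β to the quinone carbonyl that the amino group does not deactivate, so the enolised β-diketone carbon C12 adds there in a 6-endo Michael closure of ring B, after which loss of the benzylic hydroxyl as water and enolisation aromatise ring B and excess oxidant returns the aminohydroquinone to the quinone; the closest known reactions are the Teuber oxidation of 3,5-disubstituted phenols to p-quinones and the Michael addition of 1,3-dicarbonyl compounds to quinones, and the sequence copies the spontaneous cyclisation proposed for the hydroxylated aminohydroxybenzoate tetraketide in rifamycin biosynthesis.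

**Compound list**
1 | (4R)-4-benzyl-3-propanoyl-1,3-oxazolidin-2-one | CCC(=O)N1[C@H](Cc2ccccc2)COC1=O | starting material
2 | propanal | CCC=O | starting material
3 | dibutylboron (Z)-enolate of 1 | C/C=C(\OB(CCCC)CCCC)N1[C@H](Cc2ccccc2)COC1=O | intermediate
4 | (4R)-4-benzyl-3-[(2R,3S)-3-hydroxy-2-methylpentanoyl]-1,3-oxazolidin-2-one | CC[C@H](O)[C@@H](C)C(=O)N1[C@H](Cc2ccccc2)COC1=O | intermediate
5 | (4R)-4-benzyl-3-[(2R)-2-methyl-3-oxopentanoyl]-1,3-oxazolidin-2-one | CCC(=O)[C@@H](C)C(=O)N1[C@H](Cc2ccccc2)COC1=O | intermediate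
6 | methacrolein (2-methylprop-2-enal) | CC(=C)C=O | starting material
7 | dicyclohexylboron (E)-enolate of 5 | C/C=C(/OB(C1CCCCC1)C1CCCCC1)[C@@H](C)C(=O)N1[C@H](Cc2ccccc2)COC1=O | intermediate
8 | (4R)-4-benzyl-3-[(2R,4S,5R)-5-hydroxy-2,4,6-trimethyl-3-oxohept-6-enoyl]-1,3-oxazolidin-2-one | CC(=C)[C@H](O)[C@H](C)C(=O)[C@@H](C)C(=O)N1[C@H](Cc2ccccc2)COC1=O | intermediate
9 | (4R)-4-benzyl-3-[(2R,3S,4R,5R)-3,5-dihydroxy-2,4,6-trimethylhept-6-enoyl]-1,3-oxazolidin-2-one | CC(=C)[C@H](O)[C@H](C)[C@H](O)[C@@H](C)C(=O)N1[C@H](Cc2ccccc2)COC1=O | intermediate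
10 | (4R)-4-benzyl-3-[(2R,3S,4R,5R)-2,4,6-trimethyl-3,5-bis(triethylsilyloxy)hept-6-enoyl]-1,3-oxazolidin-2-one | CC(=C)[C@H](O[Si](CC)(CC)CC)[C@H](C)[C@H](O[Si](CC)(CC)CC)[C@@H](C)C(=O)N1[C@H](Cc2ccccc2)COC1=O | intermediate
11 | B-alkyl-9-borabicyclo[3.3.1]nonane adduct of 10 (boron on C7, new C6 centre as in 12) | C1CCC2CCCC1B2C[C@H](C)[C@H](O[Si](CC)(CC)CC)[C@H](C)[C@H](O[Si](CC)(CC)CC)[C@@H](C)C(=O)N1[C@H](Cc2ccccc2)COC1=O | intermediate
12 | (2R,3S,4S,5S,6S)-7-hydroxy-2,4,6-trimethyl-3,5-bis(triethylsilyloxy)heptanoic acid | OC[C@H](C)[C@H](O[Si](CC)(CC)CC)[C@H](C)[C@H](O[Si](CC)(CC)CC)[C@@H](C)C(=O)O | intermediate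
13 | (2R,3S,4S,5R,6R)-2,4,6-trimethyl-7-oxo-3,5-bis(triethylsilyloxy)heptanoic acid | O=C[C@H](C)[C@H](O[Si](CC)(CC)CC)[C@H](C)[C@H](O[Si](CC)(CC)CC)[C@@H](C)C(=O)O | intermediate
14 | 2-[(2Z)-but-2-en-1-yl]-4,4,5,5-tetramethyl-1,3,2-dioxaborolane | C/C=C\CB1OC(C)(C)C(C)(C)O1 | starting material
15 | (2R,3S,4S,5S,6S,7S,8R)-7-hydroxy-2,4,6,8-tetramethyl-3,5-bis(triethylsilyloxy)dec-9-enoic acid | C=C[C@@H](C)[C@H](O)[C@H](C)[C@H](O[Si](CC)(CC)CC)[C@H](C)[C@H](O[Si](CC)(CC)CC)[C@@H](C)C(=O)O | intermediate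
16 | 3-methylbut-3-en-2-one | CC(=O)C(C)=C | starting material
17 | N-methoxy-N-methylpropanamide | CCC(=O)N(C)OC | starting material
18 | lithium 3-methylbuta-1,3-dien-2-olate | [Li+].[O-]C(=C)C(C)=C | intermediate
19 | 2-methylhept-1-ene-3,5-dione | C=C(C)C(=O)CC(=O)CC | intermediate
20 | 3-hydroxy-5-nitrobenzaldehyde | O=Cc1cc(O)cc([N+](=O)[O-])c1 | starting material
21 | dilithium 1,3-dianion of 19 | [Li+].[Li+].C=C(C)C([O-])=CC([O-])=CC | intermediate
22 | 1-hydroxy-1-(3-hydroxy-5-nitrophenyl)-2,6-dimethylhept-6-ene-3,5-dione (diastereomer mixture) | C=C(C)C(=O)CC(=O)C(C)C(O)c1cc(O)cc([N+](=O)[O-])c1 | intermediate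
23 | (2R,3S,4S,5S,6S,7S,8R,9E)-7,15-dihydroxy-15-(3-hydroxy-5-nitrophenyl)-2,4,6,8,10,14-hexamethyl-11,13-dioxo-3,5-bis(triethylsilyloxy)pentadec-9-enoic acid (C14/C15 mixture) | OC(c1cc(O)cc([N+](=O)[O-])c1)C(C)C(=O)CC(=O)/C(C)=C/[C@@H](C)[C@H](O)[C@H](C)[C@H](O[Si](CC)(CC)CC)[C@H](C)[C@H](O[Si](CC)(CC)CC)[C@@H](C)C(=O)O | intermediate
24 | (2R,3S,4S,5S,6S,7S,8R,9E)-15-(3-amino-5-hydroxyphenyl)-3,5,7,15-tetrahydroxy-2,4,6,8,10,14-hexamethyl-11,13-dioxopentadec-9-enoic acid (C14/C15 mixture) | OC(c1cc(O)cc(N)c1)C(C)C(=O)CC(=O)/C(C)=C/[C@@H](C)[C@H](O)[C@H](C)[C@H](O)[C@H](C)[C@H](O)[C@@H](C)C(=O)O | intermediate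
25 | (2R,3S,4S,5S,6S,7S,8R,9E)-15-(5-amino-3,6-dioxocyclohexa-1,4-dien-1-yl)-3,5,7,15-tetrahydroxy-2,4,6,8,10,14-hexamethyl-11,13-dioxopentadec-9-enoic acid | O=C1C=C(C(O)C(C)C(=O)CC(=O)/C(C)=C/[C@@H](C)[C@H](O)[C@H](C)[C@H](O)[C@H](C)[C@H](O)[C@@H](C)C(=O)O)C(=O)C(N)=C1 | intermediate
26 | (2R,3S,4S,5S,6S,7S,8R,9E)-11-(6-amino-4,5,8-trihydroxy-3-methyl-2-oxo-1,2,3,4-tetrahydronaphthalen-1-yl)-3,5,7-trihydroxy-2,4,6,8,10-pentamethyl-11-oxoundec-9-enoic acid (ring centres unassigned) | Nc1cc(O)c2C(C(=O)/C(C)=C/[C@@H](C)[C@H](O)[C@H](C)[C@H](O)[C@H](C)[C@H](O)[C@@H](C)C(=O)O)C(=O)C(C)C(O)c2c1O | intermediate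
27 | (2R,3S,4S,5S,6S,7S,8R,9E)-11-(6-amino-2,5,8-trihydroxy-3-methylnaphthalen-1-yl)-3,5,7-trihydroxy-2,4,6,8,10-pentamethyl-11-oxoundec-9-enoic acid | Nc1cc(O)c2c(C(=O)/C(C)=C/[C@@H](C)[C@H](O)[C@H](C)[C@H](O)[C@H](C)[C@H](O)[C@@H](C)C(=O)O)c(O)c(C)cc2c1O | intermediate
28 | (2R,3S,4S,5S,6S,7S,8R,9E)-11-(6-amino-2-hydroxy-3-methyl-5,8-dioxo-5,8-dihydronaphthalen-1-yl)-3,5,7-trihydroxy-2,4,6,8,10-pentamethyl-11-oxoundec-9-enoic acid (CNP0287228.1) | C/C(=C\[C@@H](C)[C@H](O)[C@H](C)[C@H](O)[C@H](C)[C@H](O)[C@@H](C)C(=O)O)C(=O)c1c(O)c(C)cc2c1C(=O)C=C(N)C2=O | target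

**Step count and risks**
Total step count: 13. Longest linear sequence: 11 steps (steps 1–8, 11, 12, 13, from compound 1); the head group takes 2 steps (9, 10).

The three steps most likely to fail:

Step 13 (oxidative ring-B closure). The Teuber oxidation must attack the hindered para position of an unprotected aminophenol, and the quinone must cyclise before it condenses with itself. The fallback brings the second quinone oxygen in with the arene, so no phenol C–H oxidation is needed. It sets out from dianion 21, which is added to commercial 2-hydroxy-5-methoxy-3-nitrobenzaldehyde to give 1-hydroxy-1-(2-hydroxy-5-methoxy-3-nitrophenyl)-2,6-dimethylhept-6-ene-3,5-dione F1. Cross-metathesis of F1 with 15 under the step 11 conditions gives the bis-silyl nitro seco acid F2, and Zn in AcOH/THF/H2O gives the 3-amino-2-hydroxy-5-methoxyphenyl seco acid F3. Oxidative demethylation of this p-methoxy-o-aminophenol with PhI(OAc)2 in MeCN/pH 7 buffer at 0 °C, then air, gives aminoquinone 25, where the route is rejoined and runs on through 26 and 27 to 28.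

Step 11 (cross-metathesis). Both alkenes are hindered and the β-diketone can bind ruthenium. The fallback makes the C9=C10 bond by carbonyl olefination. It sets out from 15, which is ozonised (O3, CH2Cl2/MeOH, −78 °C; PPh3) to (2R,3S,4S,5S,6S,7R,8S)-7-hydroxy-2,4,6,8-tetramethyl-9-oxo-3,5-bis(triethylsilyloxy)nonanoic acid F4. The 1,3-dianion of commercial diethyl (3-oxobutan-2-yl)phosphonate (NaH, then n-BuLi) is acylated with 17 to give diethyl (3,5-dioxoheptan-2-yl)phosphonate F5. Horner–Wadsworth–Emmons reaction of F4 with F5 (Ba(OH)2, wet THF) gives the ethyl-terminated E-enedione acid F6. Its polyanion (excess LiN(iPr)2, THF, −78 °C) is added to 20, and the route is rejoined at 23.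

Step 12 (nitro reduction with desilylation). The enone, the ketol and the δ-hydroxy acid all have to survive zinc and aqueous acid. The fallback reduces the nitro group on the small head group and carries the nitrogen as a fluoride-labile carbamate. It sets out from 22, which is reduced (Zn, NH4Cl, MeOH/H2O) to 1-(3-amino-5-hydroxyphenyl)-1-hydroxy-2,6-dimethylhept-6-ene-3,5-dione F7. This is acylated on nitrogen with 2,5-dioxopyrrolidin-1-yl 2-(trimethylsilyl)ethyl carbonate (NaHCO3, dioxane/H2O) to give the 2-(trimethylsilyl)ethyl carbamate F8. Cross-metathesis of F8 with 15 gives the protected seco acid F9, and Bu4NF buffered with AcOH in THF removes both silyl ethers and the carbamate, rejoining the route at 24.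

**Further compounds**
F1 | step 13 | 1-hydroxy-1-(2-hydroxy-5-methoxy-3-nitrophenyl)-2,6-dimethylhept-6-ene-3,5-dione | C=C(C)C(=O)CC(=O)C(C)C(O)c1cc(OC)cc([N+](=O)[O-])c1O
F2 | step 13 | (2R,3S,4S,5S,6S,7S,8R,9E)-7,15-dihydroxy-15-(2-hydroxy-5-methoxy-3-nitrophenyl)-2,4,6,8,10,14-hexamethyl-11,13-dioxo-3,5-bis(triethylsilyloxy)pentadec-9-enoic acid | OC(c1cc(OC)cc([N+](=O)[O-])c1O)C(C)C(=O)CC(=O)/C(C)=C/[C@@H](C)[C@H](O)[C@H](C)[C@H](O[Si](CC)(CC)CC)[C@H](C)[C@H](O[Si](CC)(CC)CC)[C@@H](C)C(=O)O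
F3 | step 13 | (2R,3S,4S,5S,6S,7S,8R,9E)-15-(3-amino-2-hydroxy-5-methoxyphenyl)-3,5,7,15-tetrahydroxy-2,4,6,8,10,14-hexamethyl-11,13-dioxopentadec-9-enoic acid | OC(c1cc(OC)cc(N)c1O)C(C)C(=O)CC(=O)/C(C)=C/[C@@H](C)[C@H](O)[C@H](C)[C@H](O)[C@H](C)[C@H](O)[C@@H](C)C(=O)O
F4 | step 11 | (2R,3S,4S,5S,6S,7R,8S)-7-hydroxy-2,4,6,8-tetramethyl-9-oxo-3,5-bis(triethylsilyloxy)nonanoic acid | O=C[C@@H](C)[C@H](O)[C@H](C)[C@H](O[Si](CC)(CC)CC)[C@H](C)[C@H](O[Si](CC)(CC)CC)[C@@H](C)C(=O)O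
F5 | step 11 | diethyl (3,5-dioxoheptan-2-yl)phosphonate | CCOP(=O)(OCC)C(C)C(=O)CC(=O)CC
F6 | step 11 | (2R,3S,4S,5S,6S,7S,8R,9E)-7-hydroxy-2,4,6,8,10-pentamethyl-11,13-dioxo-3,5-bis(triethylsilyloxy)pentadec-9-enoic acid | CCC(=O)CC(=O)/C(C)=C/[C@@H](C)[C@H](O)[C@H](C)[C@H](O[Si](CC)(CC)CC)[C@H](C)[C@H](O[Si](CC)(CC)CC)[C@@H](C)C(=O)O
F7 | step 12 | 1-(3-amino-5-hydroxyphenyl)-1-hydroxy-2,6-dimethylhept-6-ene-3,5-dione | C=C(C)C(=O)CC(=O)C(C)C(O)c1cc(O)cc(N)c1
F8 | step 12 | 2-(trimethylsilyl)ethyl N-[3-hydroxy-5-(1-hydroxy-2,6-dimethyl-3,5-dioxohept-6-en-1-yl)phenyl]carbamate | C=C(C)C(=O)CC(=O)C(C)C(O)c1cc(O)cc(NC(=O)OCC[Si](C)(C)C)c1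
F9 | step 12 | (2R,3S,4S,5S,6S,7S,8R,9E)-7,15-dihydroxy-15-[3-hydroxy-5-({[2-(trimethylsilyl)ethoxy]carbonyl}amino)phenyl]-2,4,6,8,10,14-hexamethyl-11,13-dioxo-3,5-bis(triethylsilyloxy)pentadec-9-enoic acid | OC(c1cc(O)cc(NC(=O)OCC[Si](C)(C)C)c1)C(C)C(=O)CC(=O)/C(C)=C/[C@@H](C)[C@H](O)[C@H](C)[C@H](O[Si](CC)(CC)CC)[C@H](C)[C@H](O[Si](CC)(CC)CC)[C@@H](C)C(=O)O
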